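**Retrosynthetic overview**
- The (Z)-cinnamic acid comes from the (E)-acid by contra-thermodynamic photoisomerisation; the (E)-acid comes from an aryl aldehyde and malonic acid.
- The acetate comes from the secondary allylic alcohol.
- Key disconnection: the aryl–CH2 bond, made by a light-driven nickel 4,1-hydroarylation of a chiral 2-substituted 1,3-diene with an aryl bromide. This step also sets the (E)-trisubstituted alkene.
- The diene comes from (−)-trans-pinocarveol by retro-[2+2] opening of the cyclobutane. This terpene supplies the only stereocentre, which is never a reacting centre.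
- No ring is formed. The benzene ring is bought, and both carbocycles of the pinane are opened in one step.

Assumption: (−)-trans-pinocarveol, (1S,3R,5S), is taken as a purchasable terpene-pool material (also available in one step from (+)-α-pinene oxide).

**Step 1**
Reactants: 1 (−)-trans-pinocarveol [(1S,3R,5S)-6,6-dimethyl-2-methylidenebicyclo[3.1.1]heptan-3-ol]
Product: 2 (4R)-7-methyl-3-methylideneocta-1,6-dien-4-ol
Conditions: flash vacuum pyrolysis, quartz tube, 520 °C, 0.1–0.5 mbar, contact time ca. 20–50 ms, trap at −78 °C, then distillation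
Reagents that add atoms: none
Why: Thermal retro-[2+2] cycloreversion of a vinylcyclobutane (the β-pinene-to-myrcene reaction type), in which homolysis of the strained C1–C6 bond gives an allyl/tertiary 1,4-diradical that cleaves C5–C7 to the 1,3-diene and the prenyl alkene, while the carbinol carbon (R, bought in 1) is not part of any breaking bond and is carried through unchanged.

**Step 2**
Reactants: 2 (4R)-7-methyl-3-methylideneocta-1,6-dien-4-ol (1.0 equiv); 3 3-bromo-4-methoxybenzaldehyde (1.5 equiv)
Product: 4 3-[(2E,4R)-4-hydroxy-3,7-dimethylocta-2,6-dien-1-yl]-4-methoxybenzaldehyde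
Conditions: NiBr2·DME (10 mol %), 4,4'-di-tert-butyl-2,2'-bipyridine (12 mol %), 4CzIPN [2,4,5,6-tetrakis(carbazol-9-yl)isophthalonitrile] (2 mol %), Hantzsch ester (1.5 equiv), Na2CO3 (1.5 equiv), degassed DMA, 450 nm LEDs, 25 °C
Reagents that add atoms: none
Why: Proposed new method: light-driven nickel hydride 4,1-hydroarylation of a 2-substituted 1,3-diene, in which photoreduced bipyridine-ligated zerovalent nickel binds the diene of 2 in its s-cis form and is protonated (by oxidised Hantzsch ester or bicarbonate) at the methylidene CH2 to give the more substituted η3-allyl with the new methyl anti and the carbinol arm syn, one-electron reduction gives a monovalent nickel allyl that adds aryl bromide 3, and C(sp2)–C(sp3) reductive elimination from trivalent nickel at the unhindered CH2 terminus gives the linear (E)-alkene with the R carbinol centre a spectator; the closest known reactions are nickel hydride hydroarylation of 1,3-dienes with aryl halides and silanes (branched 1,2-adducts on aryl dienes) and iron-catalysed 1,4-hydroboration of myrcene-type dienes (same E-selective 1,4-delivery), neither shown with photochemical hydride generation on a branched diene bearing a free hydroxyl stereocentre.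

**Step 3**
Reactants: 4 3-[(2E,4R)-4-hydroxy-3,7-dimethylocta-2,6-dien-1-yl]-4-methoxybenzaldehyde
Product: 5 (2E,4R)-1-(5-formyl-2-methoxyphenyl)-3,7-dimethylocta-2,6-dien-4-yl acetate
Conditions: Ac2O (1.5 equiv), pyridine (3 equiv), DMAP (5 mol %), CH2Cl2, 0 °C to rt
Reagents that add atoms: acetic anhydride, CC(=O)OC(C)=O
Why: DMAP-catalysed O-acylation (nucleophilic acyl transfer) of the secondary allylic alcohol, which leaves the C–O bond of the stereocentre intact (retention, R) and does not touch the aryl aldehyde.

**Step 4**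
Reactants: 5 (2E,4R)-1-(5-formyl-2-methoxyphenyl)-3,7-dimethylocta-2,6-dien-4-yl acetate
Product: 7 (2E)-3-{3-[(2E,4R)-4-(acetyloxy)-3,7-dimethylocta-2,6-dien-1-yl]-4-methoxyphenyl}prop-2-enoic acid, via arylidenemalonic acid 6 (not isolated)
Conditions: malonic acid (2 equiv), pyridine, piperidine (10 mol %), 80 °C
Reagents that add atoms: malonic acid, OC(=O)CC(=O)O
Why: Knoevenagel condensation in its Doebner modification, where condensation with malonic acid and decarboxylation in pyridine gives the free (E)-cinnamic acid directly, so no ester hydrolysis is needed and the secondary acetate survives the weakly basic medium.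

**Step 5**
Reactants: 7 (2E)-3-{3-[(2E,4R)-4-(acetyloxy)-3,7-dimethylocta-2,6-dien-1-yl]-4-methoxyphenyl}prop-2-enoic acid
Product: 8 (2Z)-3-{3-[(2E,4R)-4-(acetyloxy)-3,7-dimethylocta-2,6-dien-1-yl]-4-methoxyphenyl}prop-2-enoic acid
Conditions: fac-Ir(ppy)3 [tris(2-phenylpyridinato)iridium] (1 mol %), degassed MeCN (0.02 M), 450 nm LEDs, 25 °C; Z acid separated by chromatography, recovered 7 re-irradiated
Reagents that add atoms: none
Why: Triplet energy-transfer E-to-Z photoisomerisation, in which the planar (E)-cinnamic acid accepts triplet energy from the iridium sensitiser while the twisted (Z)-acid is a poorer acceptor and accumulates, and the isolated trisubstituted alkenes, the acetate and the stereocentre lie outside the sensitiser's reach.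

**Compound list**
1 | (−)-trans-pinocarveol, (1S,3R,5S)-6,6-dimethyl-2-methylidenebicyclo[3.1.1]heptan-3-ol | C=C1[C@H](O)C[C@@H]2C[C@H]1C2(C)C | starting material
2 | (4R)-7-methyl-3-methylideneocta-1,6-dien-4-ol | C=CC(=C)[C@H](O)CC=C(C)C | intermediate
3 | 3-bromo-4-methoxybenzaldehyde | COc1ccc(C=O)cc1Br | starting material
4 | 3-[(2E,4R)-4-hydroxy-3,7-dimethylocta-2,6-dien-1-yl]-4-methoxybenzaldehyde | COc1ccc(C=O)cc1C/C=C(\C)[C@H](O)CC=C(C)C | intermediate
5 | (2E,4R)-1-(5-formyl-2-methoxyphenyl)-3,7-dimethylocta-2,6-dien-4-yl acetate | COc1ccc(C=O)cc1C/C=C(\C)[C@@H](CC=C(C)C)OC(C)=O | intermediate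
6 | 2-({3-[(2E,4R)-4-(acetyloxy)-3,7-dimethylocta-2,6-dien-1-yl]-4-methoxyphenyl}methylidene)propanedioic acid | COc1ccc(C=C(C(=O)O)C(=O)O)cc1C/C=C(\C)[C@@H](CC=C(C)C)OC(C)=O | intermediate (not isolated)
7 | (2E)-3-{3-[(2E,4R)-4-(acetyloxy)-3,7-dimethylocta-2,6-dien-1-yl]-4-methoxyphenyl}prop-2-enoic acid | COc1ccc(/C=C/C(=O)O)cc1C/C=C(\C)[C@@H](CC=C(C)C)OC(C)=O | intermediate
8 | (2Z)-3-{3-[(2E,4R)-4-(acetyloxy)-3,7-dimethylocta-2,6-dien-1-yl]-4-methoxyphenyl}prop-2-enoic acid | COc1ccc(/C=C\C(=O)O)cc1C/C=C(\C)[C@@H](CC=C(C)C)OC(C)=O | target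

**Totals**
Total step count: 5. Longest linear sequence: 5 steps (1 to 8).

**Three steps most likely to fail**

Step 2 (the new hydroarylation).
- Risks: hydrodebromination of 3; branched or 1,2-adducts; the Z alkene if a free allyl radical path takes over; redox isomerisation of the allylic alcohol through reversible β-hydride elimination at the carbinol carbon (check ee of 4 by chiral HPLC).
- Fallback, known chemistry, from 2 and 3 back to 4: 2 is silylated (Et3SiCl, imidazole, DMF) to the triethylsilyl ether of 2 F1. Iron-catalysed 1,4-hydroboration with pinacolborane (FeCl2 with a 2-iminopyridine ligand, Mg, Et2O, rt) puts hydrogen on the methylidene carbon and boron on the vinyl terminus with E geometry, giving the (E)-allylboronic acid pinacol ester F2. Separately, 3 is masked (HC(OMe)3, cat. TsOH, MeOH) as the dimethyl acetal of 3 F3, so that the allylboronate cannot add to the aldehyde. A ligand-controlled α-selective Suzuki–Miyaura coupling of F2 with F3 (Pd(OAc)2, bulky dialkylbiarylphosphine, K3PO4, THF–H2O, 40 °C) gives the silyl-protected coupled acetal F4. 1 M HCl in THF then removes the silyl ether and the acetal and returns the route at 4.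

Step 1 (gas-phase cycloreversion).
- Risks: hydrogen-shift isomers (p-menthadienols) from the diradical; loss of 2 in the hot zone by retro-ene cleavage of the homoallylic alcohol and by oxy-Cope rearrangement.
- Fallback, from 1 back to 2: 1 is silylated (Me3SiCl, imidazole, CH2Cl2) to the trimethylsilyl ether of 1 F5. F5 is passed with N2 carrier through a packed quartz flow tube at 480–500 °C. With no O–H there is no retro-ene channel and no keto sink for the Cope product, so the trimethylsilyl ether of 2 F6 is expected to survive. K2CO3 (cat.) in MeOH then returns the route at 2.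

Step 5 (photoisomerisation).
- Risks: only a moderate Z:E photostationary ratio (about 4:1 is expected but unconfirmed for this acid) and a difficult Z/E separation of the acids.
- Fallback, from 5 straight to 8, replacing steps 4 and 5: Still–Gennari olefination of 5 with 2-(trimethylsilyl)ethyl bis(2,2,2-trifluoroethyl)phosphonoacetate (KN(SiMe3)2, 18-crown-6, THF, −78 °C) gives the (Z)-2-(trimethylsilyl)ethyl ester of the target F7. Bu4NF in THF at 0 °C, followed by cold dilute HCl work-up, frees the acid without touching the acetate and arrives at 8.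

**Further compounds**
F1 | step 2 | triethyl{[(4R)-7-methyl-3-methylideneocta-1,6-dien-4-yl]oxy}silane | C=CC(=C)[C@H](O[Si](CC)(CC)CC)CC=C(C)C
F2 | step 2 | (2E,4R)-3,7-dimethyl-4-(triethylsilyloxy)octa-2,6-dien-1-ylboronic acid pinacol ester | CC1(C)OB(C/C=C(\C)[C@H](O[Si](CC)(CC)CC)CC=C(C)C)OC1(C)C
F3 | step 2 | 2-bromo-4-(dimethoxymethyl)-1-methoxybenzene | COc1ccc(C(OC)OC)cc1Br
F4 | step 2 | {[(2E,4R)-1-[5-(dimethoxymethyl)-2-methoxyphenyl]-3,7-dimethylocta-2,6-dien-4-yl]oxy}triethylsilane | COc1ccc(C(OC)OC)cc1C/C=C(\C)[C@H](O[Si](CC)(CC)CC)CC=C(C)C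
F5 | step 1 | {[(1S,3R,5S)-6,6-dimethyl-2-methylidenebicyclo[3.1.1]heptan-3-yl]oxy}trimethylsilane | C=C1[C@H](O[Si](C)(C)C)C[C@@H]2C[C@H]1C2(C)C
F6 | step 1 | trimethyl{[(4R)-7-methyl-3-methylideneocta-1,6-dien-4-yl]oxy}silane | C=CC(=C)[C@H](O[Si](C)(C)C)CC=C(C)C
F7 | step 5 | 2-(trimethylsilyl)ethyl (2Z)-3-{3-[(2E,4R)-4-(acetyloxy)-3,7-dimethylocta-2,6-dien-1-yl]-4-methoxyphenyl}prop-2-enoate | COc1ccc(/C=C\C(=O)OCC[Si](C)(C)C)cc1C/C=C(\C)[C@@H](CC=C(C)C)OC(C)=O
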